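**Retrosynthetic overview**
1. The target is 5,2',5'-trihydroxy-7,3',4'-trimethoxyflavone; the last step is hydrogenolysis of two benzyl ethers on the B-ring hydroquinone.
2. The pyranone C-ring is cut at O1–C2 and C2=C3, going back to a 2',6'-dihydroxychalcone (oxidative cyclisation with I2/DMSO).
3. The chalcone Cα=Cβ bond is cut by Claisen–Schmidt condensation into 2',6'-dihydroxy-4'-methoxyacetophenone (A-ring, bought) and 2,5-bis(benzyloxy)-3,4-dimethoxybenzaldehyde (B-ring).
4. The B-ring aldehyde comes from 2-hydroxy-3,4-dimethoxybenzaldehyde by para-hydroxylation (Elbs) and double O-benzylation.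
5. Ring order: both benzene rings are bought; only the pyranone ring is built, last.

Assumption: the target has no stereocentre and no stereogenic axis or double bond, so "single enantiomer" needs no stereocontrol; the racemic centres in 6 and 8 and the E-alkene in 7 are all erased before the target. The route is designed from known reaction types and has not been run.

**Step 1**
Reactants: 1 2-hydroxy-3,4-dimethoxybenzaldehyde
Product: 3 2,5-dihydroxy-3,4-dimethoxybenzaldehyde, via aryl sulfate potassium salt 2 (not isolated)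
Conditions: K2S2O8 (1.1 equiv), 10% aq KOH, 0 °C to rt, 24 h; then conc. HCl, 90 °C, 30 min, N2
Reagents that add atoms: potassium persulfate, [K+].[K+].[O-]S(=O)(=O)OOS(=O)(=O)[O-]
Why: Elbs persulfate oxidation, in which the phenoxide attacks peroxydisulfate through its only free para carbon (C5; the ortho position carries OMe) and the aryl sulfate is hydrolysed by acid to the hydroquinone; no stereocentre is formed.

**Step 2**
Reactants: 3 2,5-dihydroxy-3,4-dimethoxybenzaldehyde
Product: 4 2,5-bis(benzyloxy)-3,4-dimethoxybenzaldehyde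
Conditions: BnBr (2.4 equiv), K2CO3 (3 equiv), DMF, 60 °C, N2
Reagents that add atoms: benzyl bromide, BrCc1ccccc1
Why: Williamson ether synthesis (SN2 of both phenoxides on benzyl bromide) masks the air-sensitive hydroquinone while the non-enolisable aldehyde is untouched.

**Step 3**
Reactants: 4 2,5-bis(benzyloxy)-3,4-dimethoxybenzaldehyde; 5 1-(2,6-dihydroxy-4-methoxyphenyl)ethan-1-one
Product: 7 (E)-3-[2,5-bis(benzyloxy)-3,4-dimethoxyphenyl]-1-(2,6-dihydroxy-4-methoxyphenyl)prop-2-en-1-one, via racemic aldol adduct 6 (not isolated)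
Conditions: 50% aq KOH (excess), EtOH, rt, 48 h, N2; then cold 1 M HCl
Reagents that add atoms: none
Why: Claisen–Schmidt (crossed aldol) condensation of the methyl ketone enolate with a non-enolisable aldehyde, followed by E1cB loss of water, gives the thermodynamic E-enone and removes the transient carbinol centre.

**Step 4**
Reactants: 7 (E)-3-[2,5-bis(benzyloxy)-3,4-dimethoxyphenyl]-1-(2,6-dihydroxy-4-methoxyphenyl)prop-2-en-1-one
Product: 9 2-[2,5-bis(benzyloxy)-3,4-dimethoxyphenyl]-5-hydroxy-7-methoxy-4H-chromen-4-one, via racemic flavanone 8 (not isolated)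
Conditions: I2 (10 mol%), DMSO, 120 °C, 3 h
Reagents that add atoms: none
Why: I2/DMSO oxidative cyclisation, in which one phenol closes by oxa-Michael addition to the flavanone and iodine-catalysed dehydrogenation (DMSO as terminal oxidant) gives the flavone, so the C2 centre is erased, the other phenol remains as the chelated 5-OH, and any flavanone carried over from step 3 converges.

**Step 5**
Reactants: 9 2-[2,5-bis(benzyloxy)-3,4-dimethoxyphenyl]-5-hydroxy-7-methoxy-4H-chromen-4-one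
Product: 10 2-(2,5-dihydroxy-3,4-dimethoxyphenyl)-5-hydroxy-7-methoxy-4H-chromen-4-one
Conditions: H2 (1 atm), 10% Pd/C, EtOAc/MeOH 1:1, rt, 3 h; filter and concentrate under Ar
Reagents that add atoms: none
Why: Catalytic hydrogenolysis cleaves both benzyl aryl ethers under neutral conditions, while the methyl ethers, the chelated 5-OH and the conjugated pyranone C2=C3 bond survive at 1 atm and room temperature.

**Compound list**
1 | 2-hydroxy-3,4-dimethoxybenzaldehyde | O=Cc1ccc(OC)c(OC)c1O | starting material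
2 | potassium 5-formyl-4-hydroxy-2,3-dimethoxyphenyl sulfate | O=Cc1cc(OS(=O)(=O)[O-])c(OC)c(OC)c1O.[K+] | intermediate
3 | 2,5-dihydroxy-3,4-dimethoxybenzaldehyde | O=Cc1cc(O)c(OC)c(OC)c1O | intermediate
4 | 2,5-bis(benzyloxy)-3,4-dimethoxybenzaldehyde | O=Cc1cc(OCc2ccccc2)c(OC)c(OC)c1OCc1ccccc1 | intermediate
5 | 1-(2,6-dihydroxy-4-methoxyphenyl)ethan-1-one (2',6'-dihydroxy-4'-methoxyacetophenone) | CC(=O)c1c(O)cc(OC)cc1O | starting material
6 | racemic 3-[2,5-bis(benzyloxy)-3,4-dimethoxyphenyl]-1-(2,6-dihydroxy-4-methoxyphenyl)-3-hydroxypropan-1-one | COc1cc(O)c(C(=O)CC(O)c2cc(OCc3ccccc3)c(OC)c(OC)c2OCc2ccccc2)c(O)c1 | intermediate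
7 | (E)-3-[2,5-bis(benzyloxy)-3,4-dimethoxyphenyl]-1-(2,6-dihydroxy-4-methoxyphenyl)prop-2-en-1-one | COc1cc(O)c(C(=O)/C=C/c2cc(OCc3ccccc3)c(OC)c(OC)c2OCc2ccccc2)c(O)c1 | intermediate
8 | racemic 2-[2,5-bis(benzyloxy)-3,4-dimethoxyphenyl]-5-hydroxy-7-methoxychroman-4-one | COc1cc(O)c2C(=O)CC(Oc2c1)c1cc(OCc2ccccc2)c(OC)c(OC)c1OCc1ccccc1 | intermediate
9 | 2-[2,5-bis(benzyloxy)-3,4-dimethoxyphenyl]-5-hydroxy-7-methoxy-4H-chromen-4-one | COc1cc(O)c2c(=O)cc(-c3cc(OCc4ccccc4)c(OC)c(OC)c3OCc3ccccc3)oc2c1 | intermediate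
10 | 2-(2,5-dihydroxy-3,4-dimethoxyphenyl)-5-hydroxy-7-methoxy-4H-chromen-4-one (achiral) | COc1cc(O)c2c(=O)cc(-c3cc(O)c(OC)c(OC)c3O)oc2c1 | target

**Totals**
Total step count: 5. Longest linear sequence: 5 (1 → 3 → 4 → 7 → 9 → 10; compound 5 is bought and enters at step 3).

**Three steps most likely to fail**

Step 1 (Elbs oxidation). Conversions are typically modest, with recovered phenol and dark over-oxidation products, and the aldehyde is exposed to alkaline oxidant. The fallback sets out from 1 and comes back at 4, installing the C5 oxygen through a halogen instead of by direct oxidation. Compound 1 is brominated para to the free phenol (NBS, MeCN, 0 °C) to 5-bromo-2-hydroxy-3,4-dimethoxybenzaldehyde F1. This is benzylated (BnBr, K2CO3, DMF) to 2-(benzyloxy)-5-bromo-3,4-dimethoxybenzaldehyde F2. Miyaura borylation (B2pin2, Pd(dppf)Cl2, KOAc, dioxane, 90 °C) gives 2-(benzyloxy)-3,4-dimethoxy-5-(4,4,5,5-tetramethyl-1,3,2-dioxaborolan-2-yl)benzaldehyde F3. Oxidation of the C–B bond (NaBO3·4H2O, THF/H2O, rt) gives 2-(benzyloxy)-5-hydroxy-3,4-dimethoxybenzaldehyde F4, and a second benzylation (BnBr, K2CO3, DMF) gives 4.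

Step 3 (Claisen–Schmidt with the unprotected 2',6'-dihydroxyacetophenone). The phenoxide dianion of 5 enolises poorly, so the condensation may stall or give chalcone/flavanone mixtures in low yield. The fallback sets out from 5 and comes back at 10, changing the protecting-group plan so that only one phenoxide is present. Compound 5 is monobenzylated (BnBr 1.0 equiv, K2CO3, acetone, reflux; the second OH stays hydrogen-bonded to the ketone) to 1-[2-(benzyloxy)-6-hydroxy-4-methoxyphenyl]ethan-1-one F5. Condensation with 4 (KOH, EtOH, rt) gives (E)-1-[2-(benzyloxy)-6-hydroxy-4-methoxyphenyl]-3-[2,5-bis(benzyloxy)-3,4-dimethoxyphenyl]prop-2-en-1-one F6. I2/DMSO at 120 °C closes it to 5-(benzyloxy)-2-[2,5-bis(benzyloxy)-3,4-dimethoxyphenyl]-7-methoxy-4H-chromen-4-one F7. Hydrogenolysis of all three benzyl ethers (H2, Pd/C, EtOAc/MeOH) then gives 10.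

Step 4 (I2/DMSO oxidative cyclisation). At 120 °C the HI formed can attack benzyl ethers, and electrophilic iodine can iodinate C6/C8 of the electron-rich A-ring. The fallback sets out from 4 and comes back at 9, building the pyranone by a Baker–Venkataraman sequence at the correct oxidation level so no oxidant is needed. Pinnick oxidation of 4 (NaClO2, NaH2PO4, 2-methyl-2-butene, t-BuOH/H2O) gives 2,5-bis(benzyloxy)-3,4-dimethoxybenzoic acid F8. Steglich mono-esterification with 5 (EDC·HCl, DMAP, CH2Cl2) gives 2-acetyl-3-hydroxy-5-methoxyphenyl 2,5-bis(benzyloxy)-3,4-dimethoxybenzoate F9. Baker–Venkataraman acyl shift (LiHMDS, THF, −78 to 0 °C) gives 1-[2,5-bis(benzyloxy)-3,4-dimethoxyphenyl]-3-(2,6-dihydroxy-4-methoxyphenyl)propane-1,3-dione F10. Cyclodehydration (cat. TsOH, toluene, 80 °C) gives 9.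

**Further compounds**
F1 | step 1 | 5-bromo-2-hydroxy-3,4-dimethoxybenzaldehyde | O=Cc1cc(Br)c(OC)c(OC)c1O
F2 | step 1 | 2-(benzyloxy)-5-bromo-3,4-dimethoxybenzaldehyde | O=Cc1cc(Br)c(OC)c(OC)c1OCc1ccccc1
F3 | step 1 | 2-(benzyloxy)-3,4-dimethoxy-5-(4,4,5,5-tetramethyl-1,3,2-dioxaborolan-2-yl)benzaldehyde | O=Cc1cc(B2OC(C)(C)C(C)(C)O2)c(OC)c(OC)c1OCc1ccccc1
F4 | step 1 | 2-(benzyloxy)-5-hydroxy-3,4-dimethoxybenzaldehyde | O=Cc1cc(O)c(OC)c(OC)c1OCc1ccccc1
F5 | step 3 | 1-[2-(benzyloxy)-6-hydroxy-4-methoxyphenyl]ethan-1-one | CC(=O)c1c(O)cc(OC)cc1OCc1ccccc1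
F6 | step 3 | (E)-1-[2-(benzyloxy)-6-hydroxy-4-methoxyphenyl]-3-[2,5-bis(benzyloxy)-3,4-dimethoxyphenyl]prop-2-en-1-one | COc1cc(O)c(C(=O)/C=C/c2cc(OCc3ccccc3)c(OC)c(OC)c2OCc2ccccc2)c(OCc2ccccc2)c1
F7 | step 3 | 5-(benzyloxy)-2-[2,5-bis(benzyloxy)-3,4-dimethoxyphenyl]-7-methoxy-4H-chromen-4-one | COc1cc(OCc2ccccc2)c2c(=O)cc(-c3cc(OCc4ccccc4)c(OC)c(OC)c3OCc3ccccc3)oc2c1
F8 | step 4 | 2,5-bis(benzyloxy)-3,4-dimethoxybenzoic acid | OC(=O)c1cc(OCc2ccccc2)c(OC)c(OC)c1OCc1ccccc1
F9 | step 4 | 2-acetyl-3-hydroxy-5-methoxyphenyl 2,5-bis(benzyloxy)-3,4-dimethoxybenzoate | CC(=O)c1c(O)cc(OC)cc1OC(=O)c1cc(OCc2ccccc2)c(OC)c(OC)c1OCc1ccccc1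
F10 | step 4 | 1-[2,5-bis(benzyloxy)-3,4-dimethoxyphenyl]-3-(2,6-dihydroxy-4-methoxyphenyl)propane-1,3-dione | COc1cc(O)c(C(=O)CC(=O)c2cc(OCc3ccccc3)c(OC)c(OC)c2OCc2ccccc2)c(O)c1
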